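Ring labels: A = terminal 3,5-dihydroxyphenoxy ring; B = central ring (aryl ether oxygens at C1 and C3, OH at C5); C = pentasubstituted ring (C1 O–ring B, C2 OH, C3 H, C4 OH, C5 ring D, C6 OH); D = 2,4,6-trihydroxyphenyl.
Retrosynthetic cuts, in order: the nine O–CH3 bonds of a permethyl ether; the C5(ring C)–C1(ring D) biaryl bond; the C5–Br bond; the C2–O and C6–O bonds of ring C (both traced back to C–CHO); the C1(ring C)–O ether bond to ring B; the ring A–O bond to ring B.
Enabling feature: C1 of ring C holds the ring B aryloxy oxygen between the oxygenated carbons C2 and C6. These two carbons can therefore carry formyl groups first, which make C1–F electrophilic enough for ether formation. They are later exchanged for oxygen by aryl migration, and the C1 oxygen lies ortho to both migrating carbons.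
Forward order: no ring is constructed; four purchased benzene rings are joined A–B (Ullmann), then AB–C (fluoride displacement). The twofold oxidation then frees the only two phenols in the molecule, which steer bromination to ring C. C–D coupling (Suzuki) and global demethylation follow.
Stereochemistry: none to set; the target has no stereocentre, and the hindered C–D axis is not stereogenic because ring D is symmetric about it.

Key step: step 5

Remark: C3 and C5 of ring C are equivalent up to step 6; the position that is brominated there is called C5 from then on.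

Step 1
Reactants: 1 2-fluoro-5-methoxybenzaldehyde
Product: 2 2-(2-fluoro-5-methoxyphenyl)-1,3-dioxolane
Conditions: HOCH2CH2OH, p-TsOH·H2O (cat.), toluene, reflux, Dean–Stark
Reagents that add atoms: ethylene glycol, OCCO
Why: Acid-catalysed acetalisation with azeotropic removal of water is routine for benzaldehydes and masks the formyl group against the organolithium base of the next step.

Step 2
Reactants: 2 2-(2-fluoro-5-methoxyphenyl)-1,3-dioxolane
Product: 5 2-fluoro-5-methoxybenzene-1,3-dicarbaldehyde, via aryllithium 3 (not isolated), via acetal aldehyde 4 (not isolated)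
Conditions: n-BuLi, PMDTA, THF, −78 °C; DMF, −78 → 0 °C; then 2 M aq HCl, THF, rt
Reagents that add atoms: N,N-dimethylformamide, CN(C)C=O; water, O
Why: Directed ortho-metalation and formylation: with lithium saturated by the triamine the deprotonation follows C–H acidity, as in the fluorine-adjacent lithiation of 4-fluoroanisole under these conditions, so the open C–H next to fluorine should react rather than the C–H wedged between acetal and methoxy, while −78 °C prevents loss of LiF to an aryne and the acidic work-up releases both aldehydes.

Step 3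
Reactants: 6 5-methoxybenzene-1,3-diol (5-methoxyresorcinol, 3 equiv); 7 1-bromo-3,5-dimethoxybenzene
Product: 8 3-(3,5-dimethoxyphenoxy)-5-methoxyphenol
Conditions: CuI (10 mol %), picolinic acid (20 mol %), K3PO4, DMSO, 90 °C, argon
Reagents that add atoms: none
Why: Ullmann-type copper-catalysed diaryl ether synthesis tolerates electron-rich partners, the two hydroxyls of 6 are equivalent so one monoether results, and the excess of the water-soluble diol (washed out afterwards) should hold the reaction at monoarylation.

Step 4
Reactants: 5 2-fluoro-5-methoxybenzene-1,3-dicarbaldehyde; 8 3-(3,5-dimethoxyphenoxy)-5-methoxyphenol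
Product: 9 2-[3-(3,5-dimethoxyphenoxy)-5-methoxyphenoxy]-5-methoxybenzene-1,3-dicarbaldehyde
Conditions: K2CO3, DMF, rt → 50 °C
Reagents that add atoms: none
Why: Nucleophilic aromatic substitution by addition–elimination: both ortho formyl groups stabilise the Meisenheimer adduct at the fluorine-bearing carbon, so the phenoxide should build the doubly flanked ether under mild conditions where a metal-catalysed coupling onto a di-ortho-oxygenated ring would be sluggish.

Step 5
Reactants: 9 2-[3-(3,5-dimethoxyphenoxy)-5-methoxyphenoxy]-5-methoxybenzene-1,3-dicarbaldehyde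
Product: 11 2-[3-(3,5-dimethoxyphenoxy)-5-methoxyphenoxy]-5-methoxybenzene-1,3-diol, via bis-formate 10 (not isolated)
Conditions: mCPBA (3 equiv), CH2Cl2, 0 °C → rt; aq Na2S2O3/NaHCO3 wash, solvent exchange; then K2CO3 (cat.), degassed MeOH, 0 °C, argon
Reagents that add atoms: mCPBA (3-chloroperoxybenzoic acid), OOC(=O)c1cccc(Cl)c1
Why: Each formyl group adds the peracid to give a Criegee hemiperacetal, which expels 3-chlorobenzoate while the ring C carbon (C2, then C6) shifts from carbon to oxygen, so both C–O bonds arise with the former formyl carbon kept as a formate, and catalytic carbonate in methanol then passes the formyl groups to the solvent. The closest known reaction type is the Baeyer–Villiger (Dakin-type) oxidation of ortho-alkoxy and ortho-aryloxy benzaldehydes to phenol formates, the usual sequel to a fluorobenzaldehyde ether synthesis, and twofold versions on 2-oxygenated isophthalaldehydes are known. No ring is closed and no stereocentre is created. The selectivity required is aryl over hydride shift, and it is secured by the C1 aryloxy oxygen, which is ortho to both migrating carbons and stabilises the positive charge that develops there; the first shift is the harder one because the remaining formyl group still withdraws electrons, whereas the formyloxy group it leaves behind eases the second. Chemoselectivity against hydroxylation of the electron-rich rings A and B rests on peracid addition to a carbonyl being much faster than arene oxidation by an unactivated peracid at or below room temperature without strong acid. The methanolysis is run cold and degassed because the liberated 2-aryloxy-5-methoxyresorcinol is air-sensitive as its phenolate.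

Step 6
Reactants: 11 2-[3-(3,5-dimethoxyphenoxy)-5-methoxyphenoxy]-5-methoxybenzene-1,3-diol
Product: 12 4-bromo-2-[3-(3,5-dimethoxyphenoxy)-5-methoxyphenoxy]-5-methoxybenzene-1,3-diol
Conditions: NBS (1.0 equiv, slow addition in THF), CH2Cl2, −78 → −30 °C, dark
Reagents that add atoms: N-bromosuccinimide, O=C1CCC(=O)N1Br
Why: Electrophilic aromatic bromination: only ring C carries free hydroxyls, and its equivalent C3 and C5 positions are each ortho to one OH, para to the other and ortho to OMe, so they should outcompete the ether-only rings A and B, while the first bromine deactivates ring C enough to stop at the monobromide with one equivalent of reagent.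

Step 7
Reactants: 12 4-bromo-2-[3-(3,5-dimethoxyphenoxy)-5-methoxyphenoxy]-5-methoxybenzene-1,3-diol
Product: 13 2-bromo-4-[3-(3,5-dimethoxyphenoxy)-5-methoxyphenoxy]-1,3,5-trimethoxybenzene
Conditions: MeI (3 equiv), K2CO3, acetone, reflux
Reagents that add atoms: iodomethane, CI
Why: Williamson O-methylation of both phenols brings ring C to the same protecting group as the rest of the molecule and removes the acidic protons before the cross-coupling.

Step 8
Reactants: 13 2-bromo-4-[3-(3,5-dimethoxyphenoxy)-5-methoxyphenoxy]-1,3,5-trimethoxybenzene; 14 (2,4,6-trimethoxyphenyl)boronic acid (2 equiv, in portions)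
Product: 15 3-[3-(3,5-dimethoxyphenoxy)-5-methoxyphenoxy]-2,2',4,4',6,6'-hexamethoxy-1,1'-biphenyl
Conditions: Pd2(dba)3 (2.5 mol %), SPhos (10 mol %), K3PO4, toluene/H2O 10:1, 100 °C, argon
Reagents that add atoms: none
Why: Suzuki–Miyaura coupling: the bulky electron-rich biarylphosphine gives a monoligated zerovalent palladium species able to insert into the electron-rich di-ortho-substituted bromide and to form tetra-ortho-substituted biaryls, methoxy being a small ortho group, while portionwise excess boronic acid compensates for protodeboronation.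

Step 9
Reactants: 15 3-[3-(3,5-dimethoxyphenoxy)-5-methoxyphenoxy]-2,2',4,4',6,6'-hexamethoxy-1,1'-biphenyl
Product: 16 3-[3-(3,5-dihydroxyphenoxy)-5-hydroxyphenoxy]-[1,1'-biphenyl]-2,2',4,4',6,6'-hexol (CNP0133338.0)
Conditions: BBr3 (15 equiv), CH2Cl2, −78 °C → rt, argon; ice-water quench; EtOAc extraction, Sephadex LH-20
Reagents that add atoms: none
Why: Lewis-acid ether cleavage: BBr3 binds each methoxy oxygen and bromide removes the methyl group by SN2 attack, whereas the diaryl ether and biaryl bonds offer no sp3 carbon, and the low temperature avoids the acid-promoted dehydration of the 2,2'-dihydroxybiaryl to a dibenzofuran that hot HBr, HI or pyridinium chloride could cause.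

Compound list
1 | 2-fluoro-5-methoxybenzaldehyde | COc1ccc(F)c(C=O)c1 | starting material
2 | 2-(2-fluoro-5-methoxyphenyl)-1,3-dioxolane | COc1ccc(F)c(C2OCCO2)c1 | intermediate
3 | [3-(1,3-dioxolan-2-yl)-2-fluoro-5-methoxyphenyl]lithium | COc1cc([Li])c(F)c(C2OCCO2)c1 | intermediate
4 | 3-(1,3-dioxolan-2-yl)-2-fluoro-5-methoxybenzaldehyde | COc1cc(C=O)c(F)c(C2OCCO2)c1 | intermediate
5 | 2-fluoro-5-methoxybenzene-1,3-dicarbaldehyde | COc1cc(C=O)c(F)c(C=O)c1 | intermediate
6 | 5-methoxybenzene-1,3-diol (5-methoxyresorcinol) | COc1cc(O)cc(O)c1 | starting material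
7 | 1-bromo-3,5-dimethoxybenzene | COc1cc(Br)cc(OC)c1 | starting material
8 | 3-(3,5-dimethoxyphenoxy)-5-methoxyphenol | COc1cc(OC)cc(Oc2cc(O)cc(OC)c2)c1 | intermediate
9 | 2-[3-(3,5-dimethoxyphenoxy)-5-methoxyphenoxy]-5-methoxybenzene-1,3-dicarbaldehyde | COc1cc(OC)cc(Oc2cc(OC)cc(Oc3c(C=O)cc(OC)cc3C=O)c2)c1 | intermediate
10 | 2-[3-(3,5-dimethoxyphenoxy)-5-methoxyphenoxy]-5-methoxybenzene-1,3-diyl diformate | COc1cc(OC)cc(Oc2cc(OC)cc(Oc3c(OC=O)cc(OC)cc3OC=O)c2)c1 | intermediate
11 | 2-[3-(3,5-dimethoxyphenoxy)-5-methoxyphenoxy]-5-methoxybenzene-1,3-diol | COc1cc(OC)cc(Oc2cc(OC)cc(Oc3c(O)cc(OC)cc3O)c2)c1 | intermediate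
12 | 4-bromo-2-[3-(3,5-dimethoxyphenoxy)-5-methoxyphenoxy]-5-methoxybenzene-1,3-diol | COc1cc(OC)cc(Oc2cc(OC)cc(Oc3c(O)cc(OC)c(Br)c3O)c2)c1 | intermediate
13 | 2-bromo-4-[3-(3,5-dimethoxyphenoxy)-5-methoxyphenoxy]-1,3,5-trimethoxybenzene | COc1cc(OC)cc(Oc2cc(OC)cc(Oc3c(OC)cc(OC)c(Br)c3OC)c2)c1 | intermediate
14 | (2,4,6-trimethoxyphenyl)boronic acid | COc1cc(OC)c(B(O)O)c(OC)c1 | starting material
15 | 3-[3-(3,5-dimethoxyphenoxy)-5-methoxyphenoxy]-2,2',4,4',6,6'-hexamethoxy-1,1'-biphenyl | COc1cc(OC)cc(Oc2cc(OC)cc(Oc3c(OC)cc(OC)c(-c4c(OC)cc(OC)cc4OC)c3OC)c2)c1 | intermediate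
16 | 3-[3-(3,5-dihydroxyphenoxy)-5-hydroxyphenoxy]-[1,1'-biphenyl]-2,2',4,4',6,6'-hexol | Oc1cc(O)cc(Oc2cc(O)cc(Oc3c(O)cc(O)c(-c4c(O)cc(O)cc4O)c3O)c2)c1 | target

Total step count: 9.
Longest linear sequence: 8 steps (steps 1, 2, 4, 5, 6, 7, 8, 9); step 3 is the side branch.

Steps most likely to fail

Step 8. Protodeboronation of the di-ortho-methoxy boronic acid in hot aqueous base may outrun the slow transmetalation onto a hindered arylpalladium bromide. Sluggish oxidative addition and hydrodebromination would add to the loss. The fallback is a base-free Negishi coupling that sets out from 13. Purchased 1,3,5-trimethoxybenzene (COc1cc(OC)cc(OC)c1) would be lithiated between two methoxy groups with n-BuLi in THF at 0 °C to give 2,4,6-trimethoxyphenyllithium F1. Transmetalation with ZnCl2 would give (2,4,6-trimethoxyphenyl)zinc chloride F2. F2 would be coupled with 13 using Pd2(dba)3 and RuPhos in THF at 70 °C, a catalyst type established for tetra-ortho-substituted biaryls. The route is rejoined at 15.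

Step 5. Hydride rather than aryl shift may occur in the first Criegee adduct while the second formyl group still depletes ring C. Peracid hydroxylation of rings A and B may also set in if the reaction has to be prolonged. The fallback keeps the same C2–O and C6–O bond formation but removes the migrating hydrogen; it sets out from 9. Addition of MeMgBr (THF, −78 → 0 °C) would give the bis(1-hydroxyethyl) compound F3 as a diastereomer mixture. Dess–Martin periodinane would oxidise it to the diacetyl compound F4. Baeyer–Villiger oxidation with mCPBA, in which methyl is the poorest migrating group so that only the aryl carbon can shift, would give the bis-acetate F5. Methanolysis (K2CO3, degassed MeOH) returns to the route at 11.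

Step 6. Ring selectivity may be lost through attack on ring A or B, and overbromination or oxidation of the electron-rich resorcinol by NBS may also occur. The fallback installs the halogen before any electron-rich ring is present and sets out from 5. Bromination with NBS in concentrated H2SO4 at rt, directed by the methoxy group to either of its two equivalent ortho positions, would give 4-bromo-2-fluoro-5-methoxybenzene-1,3-dicarbaldehyde F6. Phenol 8 (K2CO3, DMF) would displace fluoride, which is the better nucleofuge and is flanked by both formyl groups, to give the bromo aryloxy dialdehyde F7. mCPBA would convert F7 into the bromo bis-formate F8, and methanolysis rejoins the route at 12.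

Further compounds
F1 | step 8 | 2,4,6-trimethoxyphenyllithium | COc1cc(OC)c([Li])c(OC)c1
F2 | step 8 | (2,4,6-trimethoxyphenyl)zinc chloride | COc1cc(OC)c([Zn]Cl)c(OC)c1
F3 | step 5 | 1,1'-{2-[3-(3,5-dimethoxyphenoxy)-5-methoxyphenoxy]-5-methoxybenzene-1,3-diyl}di(ethan-1-ol), mixture of diastereomers | COc1cc(OC)cc(Oc2cc(OC)cc(Oc3c(C(C)O)cc(OC)cc3C(C)O)c2)c1
F4 | step 5 | 1,1'-{2-[3-(3,5-dimethoxyphenoxy)-5-methoxyphenoxy]-5-methoxybenzene-1,3-diyl}di(ethan-1-one) | COc1cc(OC)cc(Oc2cc(OC)cc(Oc3c(C(C)=O)cc(OC)cc3C(C)=O)c2)c1
F5 | step 5 | 2-[3-(3,5-dimethoxyphenoxy)-5-methoxyphenoxy]-5-methoxybenzene-1,3-diyl diacetate | COc1cc(OC)cc(Oc2cc(OC)cc(Oc3c(OC(C)=O)cc(OC)cc3OC(C)=O)c2)c1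
F6 | step 6 | 4-bromo-2-fluoro-5-methoxybenzene-1,3-dicarbaldehyde | COc1cc(C=O)c(F)c(C=O)c1Br
F7 | step 6 | 4-bromo-2-[3-(3,5-dimethoxyphenoxy)-5-methoxyphenoxy]-5-methoxybenzene-1,3-dicarbaldehyde | COc1cc(OC)cc(Oc2cc(OC)cc(Oc3c(C=O)cc(OC)c(Br)c3C=O)c2)c1
F8 | step 6 | 4-bromo-2-[3-(3,5-dimethoxyphenoxy)-5-methoxyphenoxy]-5-methoxybenzene-1,3-diyl diformate | COc1cc(OC)cc(Oc2cc(OC)cc(Oc3c(OC=O)cc(OC)c(Br)c3OC=O)c2)c1
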